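I followed one molecule.

- teal: left-handed substrate 20 mM; right-handed substrate 20 mM; reagent 50 mM (fed, over 3.0 h); free catalyst 0.50 mM; the very flask that is asked about, followed so far
- flask: left-handed substrate 20 mM; reagent 50.0 mM (fed, over 3.0 h); free catalyst 0.50 mM; right-handed substrate 20 mM; time 30 h

teal run (percent of the left-handed substrate and right-handed substrate together charged)

| time / h | left-handed product / % | right-handed product / % |
|---|---|---|
| 1.00 | 0.9 | 0.4 |
| 2.00 | 4.1 | 1.5 |
| 3.00 | 7.6 | 2.0 |
| 6.00 | 17.8 | 4.9 |
| 12.0 | 27.8 | 8.9 |

(readings scatter by 0.3 percentage points)

- free catalyst is single-handed; left-handed substrate and right-handed substrate are mirror images of each other, charged as a racemate, each of them at the stated concentration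
- what may be going on: reagent + free catalyst + left-handed substrate -> free catalyst + left-handed product; reagent + free catalyst + right-handed substrate -> free catalyst + right-handed product; left-handed substrate <-> right-handed substrate; free catalyst -> spent catalyst A; 2 free catalyst -> spent catalyst B
- an excess is the difference of the two amounts in percent of their sum
- an excess is below zero if the other one leads

- left-handed product and right-handed product together, in percent of the left-handed substrate and right-handed substrate charged together, at 30 h
- excess of left-handed product over right-handed product in the product at 30 h
- whether the exchange between left-handed substrate and right-handed substrate keeps pace with the reaction: how far the product's excess at 30 h gets from its value without exchange to its value with instant exchange (above 80% keeps pace, below 20% hardly takes part, else lags behind)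

In the teal flask, which is the flask asked about, each substrate molecule that reacts on the single-handed free catalyst ends up as one of two products. At 3.00 h, with the two substrates still roughly level, the readings stood at 7.6% left-handed product and 2.0% right-handed product, which is 3.80 to one, with the scatter of 0.3 percentage points in each reading. I call this the fork ratio, the selectivity factor: how many times likelier a left-handed substrate molecule is to react than a right-handed one at equal amounts. Product forming at any moment then comes out as the fork ratio times the left-handed substrate, to the right-handed substrate. With the substrates kept level, as instant exchange would keep them, I reckoned an excess of 58.3%.

The forecast, from the same runs, stood lower than my mark of 58.3%: 51% of product, an excess of 45.5%, and an exchange that hardly takes part, seeing “no sign of exchange, which would make the ratio climb”.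

The flask gave 52.6% of product at an excess of 53.1%, and the exchange lags behind, getting 59% of the way.

    reagent + free catalyst + left-handed substrate → free catalyst + left-handed product (k = 1.63 M⁻² s⁻¹)
    reagent + free catalyst + right-handed substrate → free catalyst + right-handed product (k = 0.416 M⁻² s⁻¹)
    left-handed substrate ⇌ right-handed substrate (k = 1.99 × 10⁻⁵ s⁻¹)
    free catalyst → spent catalyst A (k = 3.16 × 10⁻⁶ s⁻¹)
    2 free catalyst → spent catalyst B (k = 0.0263 M⁻¹ s⁻¹)

At 30.0 h this flask held 22.1% left-handed substrate and 25.2% right-handed substrate, the relaxation half-life of the exchange by that step alone, both ways together, being 4.84 h. The fork ratio puts the product forming then at an excess of 53.9%. The flask with 12 mM of reagent held 41.4% left-handed substrate and 42.6% right-handed substrate at that time, so the fork ratio puts the product forming there at an excess of 57.4%, and its whole product stood at an excess of 57.9%.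

(The earlier runs and the new flask stem from a simulated flask for an exercise, and the scatter is random.)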